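X, the catalyst, is the charge to watch when you repeat the east run. From the north-west to the south run, [X] rises by a factor 3.00 and J at 64 min by a factor 1.97. From the north-west to the west run, twice the [E] raises J by a factor 1.09.

| flask | E | X | time |
|---|---|---|---|
| north-west | 0.200 M | 0.0100 M |  |
| south | 0.200 M | 0.0300 M |  |
| west | 0.400 M | 0.0100 M |  |
| east | 0.600 M | 0.00500 M | 64 min |

- north-west run (time / min: [J] / M): 4.9: 0.0462; 15: 0.0581; 28: 0.0629; 45: 0.0649; 64: 0.0655
- south run (time / min: [J] / M): 4.9: 0.1131; 15: 0.1261; 28: 0.1288; 45: 0.1294; 64: 0.1289
- west run (time / min: [J] / M): 4.9: 0.0579; 15: 0.0661; 28: 0.0691; 45: 0.0700; 64: 0.0713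

(scatter of a reading: 6 × 10⁻⁴ M)

- Overall: E -> J, with X as catalyst.
- Constant volume, constant temperature.
- An order is taken over about fifteen percent of the charge, up and down.

- the exponent of [E] in the starting rate at the charge of the north-west run (at the point where two percent of the E have become J) (one fixed amount of J, the same in the runs compared)
- the exponent of [X] in the starting rate at the charge of the north-west run (at the point where two percent of the E have become J)
- J in the east run at 64 min, as a share of the E charged

My reckoning for the east run needs three numbers, so test each before using it.

The first is the time. J in the west run approaches its 64 min reading at about 0.0937 /min, read between its first two readings, which is a lifetime of 10.7 min. I assume this lifetime for the east run: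

64 min / 10.7 min = 5.98 lifetimes, leaving 0.248% of the rise unfinished

With twice that lifetime, 5.03% would be unfinished, so this number matters little.

The second is the scatter, which is 0.842% of the last west reading and also matters little.

The third is J at 64 min per X charged, 7.13 in the west run, and I call it the ration of X, the turnover number. The north-west run gives 6.55, which is 8.13% lower, at [E]/[X] of 20.0 against 40.0. The east run stands at 120, so I bracket it:

west ration: 7.13 × 0.00500 M / 0.600 M = 5.94%

with the same gain once more: 6.42%

The two ends differ by 8.08% of the lower, more than either share reckoned above. I commit to the middle, 6.18%.

The forecast gives 0.55 and 1.05 for the exponents and 7.4% for J, higher than mine. Its ground is that “plateau yield rises slightly with E and scales as about X^0.75”, whereas my ration takes J in step with [X].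

    X + E → J + X (18.12 /M/min)
    2 E → Xa (1.320 /M/min)
    X + E → Ek + E (2.448 /M/min)

The east run gives 6.06%, with exponents 1.0 and 1.1. The forecast's 0.55 for [E] parts from the first: at equal J made, the west rate is 2.0 times the north-west rate. The east ration comes to 7.27, above the west reading and below k1/k3, 7.40. The turning of E into Xa changes this J very little. In the south run, the west ration times [X] asks for 0.214 M, more than the 0.200 M of E charged, and the south run reads 0.1289 M at 64 min, a ration of 4.30.

Readings and results are calculated from invented constants, and the scatter is random.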